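**Retrosynthetic overview**
1. Target 25 ⇐ angeloylation and desilylation of 21 ⇐ opening (ester methylation, O8 acetylation) of the cis-fused α-methylene γ-lactone 18. This lactone ring (O8–C12) is not in the target; it holds C7/C8 cis and carries both the ester carbon and O8.
2. 5α-OH with C4=C15 ⇐ singlet-oxygen ene reaction of a Δ4 alkene; C11=C13 ⇐ lactone methylenation; ring A ⇐ Robinson-type annulation of ethyl vinyl ketone onto ring B (Mukaiyama–Michael at C10, aldol condensation C4–C5).
3. γ-Lactone ⇐ Baeyer–Villiger expansion of a cis-fused cyclobutanone; ring B, with the C6–C7 and C8–C9 bonds, ⇐ Diels–Alder reaction of 2-silyloxy-3-methylbuta-1,3-diene (C6=C5(OSi)–C10(Me)=C9) with cyclobut-2-enone (C7=C8, C12=O, C11H2).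
4. Enabling feature: in ring B (C5–C10) the oxygen-bearing C5 and C8 are 1,4-related, C5 is next to the methyl-bearing C10, and the C8–O and C7–C11 bonds are cis. C5(O)–C10(Me) is therefore the enol-ether footprint of a 2-silyloxydiene, and C8(–O)–C12(=O)–C11–C7 is a cyclobutanone after Baeyer–Villiger insertion.
5. Ring order: four-membered ring (brought in) and ring B together (step 3); four-membered ring expanded to the γ-lactone (step 5); ring A (step 6); lactone opened (step 11).

Key step: step 3

**Remarks**
- Eudesmane numbering is used: ring A = C1–C5 and C10; ring B = C5–C10; C11, C12 (carbonyl) and C13 (methylene) form the acrylate/lactone unit; C14 is the angular methyl; C15 is the exocyclic methylene on C4. β is the face of C14.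
- Assumption: 3-bromocyclobutan-1-one is taken as a catalogue compound.
- Assumption: the facial sense of the oxazaborolidinium catalyst with cyclobut-2-enone follows that of larger cycloalkenones. The (R)-catalyst is written; its mirror image, equally accessible, takes its place if the sense is opposite.

**Route**

Step 1
Reactants: 1 3-methylbut-3-en-2-one
Product: 2 tert-butyl(dimethyl)[(3-methylbuta-1,3-dien-2-yl)oxy]silane
Conditions: TBSOTf, NEt3, Et2O, 0 °C
Reagents that add atoms: tert-butyldimethylsilyl trifluoromethanesulfonate, CC(C)(C)[Si](C)(C)OS(=O)(=O)C(F)(F)F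
Why: Soft enolisation of the methyl ketone (only the methyl side can enolise) with a silyl triflate and an amine base is the standard route to 2-silyloxy-1,3-dienes and sets no stereocentre.

Step 2
Reactants: 3 3-bromocyclobutan-1-one
Product: 4 cyclobut-2-en-1-one
Conditions: NBu3, neat, rt, vacuum transfer into a −78 °C trap; used at once as a cold CH2Cl2 solution
Reagents that add atoms: none
Why: E1cB dehydrobromination of the β-bromo ketone by a hindered tertiary amine gives the strained enone, which is separated from the ammonium salt by vacuum transfer and used cold because it oligomerises on standing.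

Step 3
Reactants: 2 tert-butyl(dimethyl)[(3-methylbuta-1,3-dien-2-yl)oxy]silane; 4 cyclobut-2-en-1-one
Product: 5 (1R,6R)-3-[(tert-butyldimethylsilyl)oxy]-4-methylbicyclo[4.2.0]oct-3-en-7-one
Conditions: (R)-1-(2-methylphenyl)-3,3-diphenyltetrahydro-1H,3H-pyrrolo[1,2-c][1,3,2]oxazaborole (20 mol %), HN(SO2CF3)2 (18 mol %), CH2Cl2, −78 °C
Reagents that add atoms: none
Why: The chiral oxazaborolidinium cation binds the cyclobutenone carbonyl and lowers its LUMO, and the 2-silyloxydiene adds in a concerted but asynchronous normal-demand [4+2] cycloaddition in which the C6–C7 bond (nucleophilic diene terminus to enone β-carbon) runs ahead of the C9–C8 bond. The closest known reaction types are the thermal Diels–Alder reactions of cyclobut-2-enone, whose ring strain makes it far more reactive than larger cycloalkenones, and the oxazaborolidinium-catalysed enantioselective Diels–Alder reactions of cycloalkenones with 2-silyloxydienes. Ring B is closed by intermolecular [4+2] cycloaddition, suprafacial on both partners, while the four-membered ring is brought in intact by the dienophile. C7 and C8 must be cis because the dienophile double bond lies in a ring, and their absolute configuration (both ring-fusion hydrogens α) is set by the catalyst, which shields one face of the bound enone. The step needs "para" regioselectivity (acyl-bearing C8 1,4 to silyloxy-bearing C5), which the strongly polarising silyloxy group should secure against the weak opposing effect of the C10 methyl; endo/exo selectivity is irrelevant because the diene termini are unsubstituted. In one operation the step delivers ring B, both of its stereocentres, a cyclobutanone that is a latent C8–O bond plus the C11–C12 unit, and the regiodefined C5=C10 silyl enol ether needed to build the quaternary C10.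

Step 4
Reactants: 5 (1R,6R)-3-[(tert-butyldimethylsilyl)oxy]-4-methylbicyclo[4.2.0]oct-3-en-7-one; 6 pent-1-en-3-one (ethyl vinyl ketone)
Product: 8 cis-fused 4-methyl-4-(3-oxopentyl)bicyclo[4.2.0]octane-3,7-dione (methyl cis to the four-membered ring), via side-chain silyl enol ether 7 (not isolated)
Conditions: HN(SO2CF3)2 (5 mol %), CH2Cl2, −78 °C; then 1 M HCl, THF, 0 °C
Reagents that add atoms: none
Why: Mukaiyama–Michael addition of the regiodefined tetrasubstituted silyl enol ether to the vinyl ketone under silyl triflimide catalysis forms the quaternary C10, the acceptor approaching the convex α face of the cis-fused bicycle (a β-side electrophile would be 1,3-syn-axial to the C8–C12 bond), so that the methyl group should end up β, cis to the cyclobutanone.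

Step 5
Reactants: 8 cis-fused 4-methyl-4-(3-oxopentyl)bicyclo[4.2.0]octane-3,7-dione
Product: 9 cis-fused 6-methyl-6-(3-oxopentyl)hexahydro-1-benzofuran-2,5-dione (methyl on the face of the lactone ring)
Conditions: 30% aq H2O2, AcOH, 0 °C → rt
Reagents that add atoms: hydrogen peroxide, OO
Why: Baeyer–Villiger oxidation is far faster for the strained cyclobutanone than for the two unstrained ketones, and the more substituted ring-fusion carbon C8 migrates with retention, which places the new oxygen on C8 on the β face and gives the cis-fused γ-lactone.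

Step 6
Reactants: 9 cis-fused 6-methyl-6-(3-oxopentyl)hexahydro-1-benzofuran-2,5-dione
Product: 11 3-oxo-13-noreudesm-4-en-12,8β-olide (7αH,8αH,10β-methyl), via ketol 10 (not isolated)
Conditions: TsOH·H2O (10 mol %), toluene, reflux, Dean–Stark trap
Reagents that add atoms: none
Why: Acid-catalysed intramolecular aldol condensation of the 1,5-diketone (the second half of a Robinson annulation) closes ring A through the C4–C5 bond and dehydrates to the conjugated 4-methyl Δ4-3-ketone, under conditions that leave the lactone and all existing stereocentres untouched.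

Step 7
Reactants: 11 3-oxo-13-noreudesm-4-en-12,8β-olide
Product: 12 3β-hydroxy-13-noreudesm-4-en-12,8β-olide
Conditions: NaBH4, CeCl3·7H2O, MeOH, −78 → −20 °C
Reagents that add atoms: none
Why: Luche reduction gives clean 1,2-reduction of the enone without touching the lactone, hydride entering axially from the α face opposite the angular C14 methyl to give the equatorial 3β-alcohol.

Step 8
Reactants: 12 3β-hydroxy-13-noreudesm-4-en-12,8β-olide
Product: 13 3β-[(tert-butyldimethylsilyl)oxy]-13-noreudesm-4-en-12,8β-olide
Conditions: TBSCl, imidazole, DMF, rt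
Reagents that add atoms: tert-butyldimethylsilyl chloride, CC(C)(C)[Si](C)(C)Cl
Why: Standard silylation of the secondary allylic alcohol masks O3 through the base- and oxidant-mediated steps that follow.

Step 9
Reactants: 13 3β-[(tert-butyldimethylsilyl)oxy]-13-noreudesm-4-en-12,8β-olide
Product: 16 3β-[(tert-butyldimethylsilyl)oxy]eudesma-4,11(13)-dien-12,8β-olide, via Mannich base 14 (not isolated), via methiodide 15 (not isolated)
Conditions: LiN(iPr)2, THF, −78 °C; [CH2=NMe2]I, −78 °C → rt; MeI, THF/MeOH, rt; sat. aq NaHCO3, rt
Reagents that add atoms: N,N-dimethylmethyleneiminium iodide (Eschenmoser's salt), C=[N+](C)C.[I-]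
Why: α-Methylenation of the lactone by the Mannich reaction of its lithium enolate with the iminium salt, followed by quaternisation and E1cB (Hofmann-type) elimination, installs C13; C11 is the only acidic position and its transient configuration is irrelevant.

Step 10
Reactants: 16 3β-[(tert-butyldimethylsilyl)oxy]eudesma-4,11(13)-dien-12,8β-olide
Product: 18 5α-hydroxy-3β-[(tert-butyldimethylsilyl)oxy]eudesma-4(15),11(13)-dien-12,8β-olide, via hydroperoxide 17 (not isolated)
Conditions: O2, 5,10,15,20-tetraphenylporphyrin (cat.), visible light, CH2Cl2, −20 °C; then PPh3, 0 °C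
Reagents that add atoms: dioxygen, O=O
Why: The Schenck ene reaction of singlet oxygen with the electron-rich tetrasubstituted C4=C5 alkene (the conjugated C11=C13 alkene is inert) should occur on the α face, opposite the axial C14 methyl and the β-oriented lactone and silyloxy groups, with abstraction of a C15 methyl hydrogen, which moves the double bond to C4=C15 and leaves a hydroperoxide that the phosphine reduces in situ to the 5α tertiary alcohol.

Step 11
Reactants: 18 5α-hydroxy-3β-[(tert-butyldimethylsilyl)oxy]eudesma-4(15),11(13)-dien-12,8β-olide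
Product: 21 methyl 8β-acetoxy-5α-hydroxy-3β-[(tert-butyldimethylsilyl)oxy]eudesma-4(15),11(13)-dien-12-oate, via potassium carboxylate 19 (not isolated), via hydroxy ester 20 (not isolated)
Conditions: KOH (1.1 equiv), THF/H2O, 0 °C → rt; evaporate; MeI, DMF, rt; then Ac2O, NEt3, 4-(dimethylamino)pyridine (cat.), rt
Reagents that add atoms: potassium hydroxide, [K+].[OH-]; iodomethane, CI; acetic anhydride, CC(=O)OC(C)=O
Why: Saponification opens the lactone at the acyl carbon with retention at C8, O-alkylation of the potassium carboxylate with iodomethane gives the methyl ester without any acid that would re-close the ring, and immediate acyl-transfer-catalysed acetylation caps the axial 8β-hydroxyl while the tertiary 5α-hydroxyl stays free.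

Step 12
Reactants: 21 methyl 8β-acetoxy-5α-hydroxy-3β-[(tert-butyldimethylsilyl)oxy]eudesma-4(15),11(13)-dien-12-oate
Product: 22 methyl 8β-acetoxy-3β,5α-dihydroxyeudesma-4(15),11(13)-dien-12-oate
Conditions: HF·pyridine, THF/pyridine, 0 °C → rt
Reagents that add atoms: none
Why: Buffered fluoride desilylation removes the secondary allylic silyl ether without touching the acetate, the acrylate or the tertiary allylic alcohol.

Step 13
Reactants: 22 methyl 8β-acetoxy-3β,5α-dihydroxyeudesma-4(15),11(13)-dien-12-oate; 23 angelic acid [(Z)-2-methylbut-2-enoic acid]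
Product: 25 methyl 8β-acetoxy-3β-angeloyloxy-5α-hydroxyeudesma-4(15),11(13)-dien-12-oate (CNP0179024.1), via mixed anhydride 24 (not isolated)
Conditions: 2,4,6-trichlorobenzoyl chloride, NEt3, toluene, rt; then 22, toluene, 80 °C
Reagents that add atoms: none
Why: Yamaguchi esterification through the mixed anhydride with 2,4,6-trichlorobenzoic acid, run without a nucleophilic amine catalyst, acylates the only reactive (secondary) hydroxyl and is the established way to transfer the angeloyl group without Z-to-E isomerisation to the tiglate.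

**Compound list**
1 | 3-methylbut-3-en-2-one | CC(=O)C(C)=C | starting material
2 | tert-butyl(dimethyl)[(3-methylbuta-1,3-dien-2-yl)oxy]silane | C=C(C)C(=C)O[Si](C)(C)C(C)(C)C | intermediate
3 | 3-bromocyclobutan-1-one | O=C1CC(Br)C1 | starting material
4 | cyclobut-2-en-1-one | O=C1C=CC1 | intermediate
5 | (1R,6R)-3-[(tert-butyldimethylsilyl)oxy]-4-methylbicyclo[4.2.0]oct-3-en-7-one (cis-fused) | O=C2C[C@H]1CC(O[Si](C)(C)C(C)(C)C)=C(C)C[C@H]12 | intermediate
6 | pent-1-en-3-one (ethyl vinyl ketone) | C=CC(=O)CC | starting material
7 | tert-butyldimethylsilyl enol ether of 8 at the side-chain ketone (enol ether geometry open) | O=C2C[C@H]1CC(=O)[C@](C)(CCC(O[Si](C)(C)C(C)(C)C)=CC)C[C@H]12 | intermediate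
8 | cis-fused 4-methyl-4-(3-oxopentyl)bicyclo[4.2.0]octane-3,7-dione, methyl cis to the four-membered ring (7αH,8αH,10β-methyl) | O=C2C[C@H]1CC(=O)[C@](C)(CCC(=O)CC)C[C@H]12 | intermediate
9 | cis-fused 6-methyl-6-(3-oxopentyl)hexahydro-1-benzofuran-2,5-dione, methyl on the face of the lactone ring (8β-O, 7β-C11, 10β-methyl) | O=C2C[C@H]1CC(=O)[C@](C)(CCC(=O)CC)C[C@H]1O2 | intermediate
10 | 5-hydroxy-3-oxo-13-noreudesman-12,8β-olide (ketol; epimers at C4 and C5) | O=C2C[C@H]1CC3(O)C(C)C(=O)CC[C@]3(C)C[C@H]1O2 | intermediate
11 | 3-oxo-13-noreudesm-4-en-12,8β-olide (7αH,8αH,10β-methyl) | O=C2C[C@H]1CC3=C(C)C(=O)CC[C@]3(C)C[C@H]1O2 | intermediate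
12 | 3β-hydroxy-13-noreudesm-4-en-12,8β-olide | O=C2C[C@H]1CC3=C(C)[C@@H](O)CC[C@]3(C)C[C@H]1O2 | intermediate
13 | 3β-[(tert-butyldimethylsilyl)oxy]-13-noreudesm-4-en-12,8β-olide | O=C2C[C@H]1CC3=C(C)[C@@H](O[Si](C)(C)C(C)(C)C)CC[C@]3(C)C[C@H]1O2 | intermediate
14 | 13-(dimethylamino)-3β-[(tert-butyldimethylsilyl)oxy]eudesm-4-en-12,8β-olide (C11 epimers) | O=C2C(CN(C)C)[C@H]1CC3=C(C)[C@@H](O[Si](C)(C)C(C)(C)C)CC[C@]3(C)C[C@H]1O2 | intermediate
15 | 13-(trimethylammonio)-3β-[(tert-butyldimethylsilyl)oxy]eudesm-4-en-12,8β-olide iodide (C11 epimers) | O=C2C(C[N+](C)(C)C)[C@H]1CC3=C(C)[C@@H](O[Si](C)(C)C(C)(C)C)CC[C@]3(C)C[C@H]1O2.[I-] | intermediate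
16 | 3β-[(tert-butyldimethylsilyl)oxy]eudesma-4,11(13)-dien-12,8β-olide | O=C2C(=C)[C@H]1CC3=C(C)[C@@H](O[Si](C)(C)C(C)(C)C)CC[C@]3(C)C[C@H]1O2 | intermediate
17 | 5α-hydroperoxy-3β-[(tert-butyldimethylsilyl)oxy]eudesma-4(15),11(13)-dien-12,8β-olide | O=C2C(=C)[C@H]1C[C@@]3(OO)C(=C)[C@@H](O[Si](C)(C)C(C)(C)C)CC[C@]3(C)C[C@H]1O2 | intermediate
18 | 5α-hydroxy-3β-[(tert-butyldimethylsilyl)oxy]eudesma-4(15),11(13)-dien-12,8β-olide | O=C2C(=C)[C@H]1C[C@@]3(O)C(=C)[C@@H](O[Si](C)(C)C(C)(C)C)CC[C@]3(C)C[C@H]1O2 | intermediate
19 | potassium 5α,8β-dihydroxy-3β-[(tert-butyldimethylsilyl)oxy]eudesma-4(15),11(13)-dien-12-oate | [K+].[O-]C(=O)C(=C)[C@H]1C[C@@]2(O)C(=C)[C@@H](O[Si](C)(C)C(C)(C)C)CC[C@]2(C)C[C@H]1O | intermediate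
20 | methyl 5α,8β-dihydroxy-3β-[(tert-butyldimethylsilyl)oxy]eudesma-4(15),11(13)-dien-12-oate | COC(=O)C(=C)[C@H]1C[C@@]2(O)C(=C)[C@@H](O[Si](C)(C)C(C)(C)C)CC[C@]2(C)C[C@H]1O | intermediate
21 | methyl 8β-acetoxy-5α-hydroxy-3β-[(tert-butyldimethylsilyl)oxy]eudesma-4(15),11(13)-dien-12-oate | COC(=O)C(=C)[C@H]1C[C@@]2(O)C(=C)[C@@H](O[Si](C)(C)C(C)(C)C)CC[C@]2(C)C[C@H]1OC(C)=O | intermediate
22 | methyl 8β-acetoxy-3β,5α-dihydroxyeudesma-4(15),11(13)-dien-12-oate | COC(=O)C(=C)[C@H]1C[C@@]2(O)C(=C)[C@@H](O)CC[C@]2(C)C[C@H]1OC(C)=O | intermediate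
23 | angelic acid, (Z)-2-methylbut-2-enoic acid | C/C=C(/C)C(=O)O | starting material
24 | angelic 2,4,6-trichlorobenzoic anhydride | C/C=C(/C)C(=O)OC(=O)c1c(Cl)cc(Cl)cc1Cl | intermediate
25 | methyl 8β-acetoxy-3β-angeloyloxy-5α-hydroxyeudesma-4(15),11(13)-dien-12-oate (CNP0179024.1) | C=C(C(=O)OC)[C@H]1C[C@@]2(O)C(=C)[C@@H](OC(=O)/C(C)=C\C)CC[C@]2(C)C[C@H]1OC(C)=O | target

**Step count and risks**

Total step count: 13. Longest linear sequence: 12 steps (step 1 or step 2, then steps 3 to 13).

Step 3, the key cycloaddition. What may go wrong: erosion of enantioselectivity by the uncatalysed background cycloaddition, or acid-induced oligomerisation of the strained enone on the cationic boron catalyst. Fallback: enantiocontrol is moved from the cycloaddition to the ring expansion. Setting out from 2 and 4, the cycloaddition is run thermally without catalyst (CH2Cl2, 0 °C → rt). This gives 5 as the racemate, that is, together with its enantiomer, the (1S,6S)-adduct F1. Step 4 is applied unchanged and gives racemic triketone, 8 together with the enantiomeric triketone F3 (through the enantiomeric side-chain silyl enol ether F2, not isolated). The Baeyer–Villiger step is then run with an enzyme of the Baeyer–Villiger monooxygenase class (cyclohexanone monooxygenase type; NADPH recycled with glucose and glucose dehydrogenase; air, buffer pH 8, 25 °C). This is a regiodivergent parallel kinetic resolution of the kind established for fused bicyclic cyclobutanones: 8 should be converted into the normal lactone 9, while F3 is converted into the constitutionally isomeric lactone with oxygen inserted on the methylene side, the abnormal lactone F4, or is left behind. Chromatographic separation returns enantioenriched 9 to the route before step 6.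

Step 4, the quaternary centre C10. What may go wrong: poor facial selectivity in the attack of the vinyl ketone on C10, since substrate control comes only from the remote cis-fused ring, or competing Mukaiyama aldol addition of the enol ether to the electrophilic cyclobutanone. Fallback: the four-membered ring is expanded first and C10 is then built under reagent control by a chiral imine. Setting out from 5, mild acid hydrolysis (1 M HCl, THF, 0 °C) gives cis-fused 4-methylbicyclo[4.2.0]octane-3,7-dione F5 (epimers at the methyl-bearing carbon, of no consequence). Baeyer–Villiger oxidation (30% H2O2, AcOH) gives the cis-fused keto lactone 6-methylhexahydro-1-benzofuran-2,5-dione F6. Condensation with (R)-1-phenylethylamine (TiCl4, NEt3, CH2Cl2, 0 °C) gives the ring-ketone imine F7. This reacts through its more substituted secondary enamine tautomer with ethyl vinyl ketone 6 (THF, rt) in an aza-ene-type Michael addition on the face dictated by the auxiliary, giving the adduct imine F8 (not isolated). Hydrolysis with aqueous acetic acid releases the auxiliary and returns to the route at 9.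

Step 10, the ene reaction. What may go wrong: abstraction of the axial C6 hydrogen instead of a C15 hydrogen (leading to the 4-hydroperoxy Δ5 isomer), or allylic rearrangement of the tertiary hydroperoxide before it is reduced. Fallback: the oxygen is introduced as an epoxide and the double bond is moved by base. The fallback sets out from 13, before methylenation, so that no Michael acceptor meets the amide base. Treatment with mCPBA (NaHCO3, CH2Cl2, 0 °C) should give, on the face opposite C14, the 4α,5α-epoxide F9. Diethylaluminium 2,2,6,6-tetramethylpiperidide (from Et2AlCl and lithium 2,2,6,6-tetramethylpiperidide; toluene, 0 °C) then isomerises the epoxide by syn removal of a proton from the least hindered β-carbon, the C15 methyl, with cleavage of the C4–O bond, to the 5α-hydroxy 4(15)-ene lactone F10. Methylenation as in step 9, with a second equivalent of LiN(iPr)2 for the tertiary hydroxyl, proceeds through the Mannich base F11 and the methiodide F12 (neither isolated) and returns to the route at 18.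

Further compounds
F1 | step 3 | (1S,6S)-3-[(tert-butyldimethylsilyl)oxy]-4-methylbicyclo[4.2.0]oct-3-en-7-one (enantiomer of 5) | O=C2C[C@@H]1CC(O[Si](C)(C)C(C)(C)C)=C(C)C[C@@H]12
F2 | step 3 | enantiomer of side-chain silyl enol ether 7 | O=C2C[C@@H]1CC(=O)[C@@](C)(CCC(O[Si](C)(C)C(C)(C)C)=CC)C[C@@H]12
F3 | step 3 | enantiomer of triketone 8 | O=C2C[C@@H]1CC(=O)[C@@](C)(CCC(=O)CC)C[C@@H]12
F4 | step 3 | abnormal lactone from F3, cis-fused 6-methyl-6-(3-oxopentyl)hexahydro-2-benzofuran-1,5-dione | O=C2OC[C@@H]1CC(=O)[C@@](C)(CCC(=O)CC)C[C@@H]12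
F5 | step 4 | cis-fused 4-methylbicyclo[4.2.0]octane-3,7-dione (epimers at the methyl carbon) | O=C2C[C@H]1CC(=O)C(C)C[C@H]12
F6 | step 4 | cis-fused 6-methylhexahydro-1-benzofuran-2,5-dione (epimers at the methyl carbon) | O=C2C[C@H]1CC(=O)C(C)C[C@H]1O2
F7 | step 4 | (R)-1-phenylethyl imine of F6 at the ring ketone | O=C2C[C@H]1CC(=N[C@H](C)c3ccccc3)C(C)C[C@H]1O2
F8 | step 4 | (R)-1-phenylethyl imine of 9 at the ring ketone | O=C2C[C@H]1CC(=N[C@H](C)c3ccccc3)[C@](C)(CCC(=O)CC)C[C@H]1O2
F9 | step 10 | 4α,5α-epoxy-3β-[(tert-butyldimethylsilyl)oxy]-13-noreudesman-12,8β-olide | O=C2C[C@H]1C[C@@]34O[C@]3(C)[C@@H](O[Si](C)(C)C(C)(C)C)CC[C@]4(C)C[C@H]1O2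
F10 | step 10 | 5α-hydroxy-3β-[(tert-butyldimethylsilyl)oxy]-13-noreudesm-4(15)-en-12,8β-olide | O=C2C[C@H]1C[C@@]3(O)C(=C)[C@@H](O[Si](C)(C)C(C)(C)C)CC[C@]3(C)C[C@H]1O2
F11 | step 10 | 13-(dimethylamino)-5α-hydroxy-3β-[(tert-butyldimethylsilyl)oxy]eudesm-4(15)-en-12,8β-olide (C11 epimers) | O=C2C(CN(C)C)[C@H]1C[C@@]3(O)C(=C)[C@@H](O[Si](C)(C)C(C)(C)C)CC[C@]3(C)C[C@H]1O2
F12 | step 10 | 13-(trimethylammonio)-5α-hydroxy-3β-[(tert-butyldimethylsilyl)oxy]eudesm-4(15)-en-12,8β-olide iodide (C11 epimers) | O=C2C(C[N+](C)(C)C)[C@H]1C[C@@]3(O)C(=C)[C@@H](O[Si](C)(C)C(C)(C)C)CC[C@]3(C)C[C@H]1O2.[I-]
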